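**Retrosynthetic overview**

1. The lactone ring (C1–O2–C3–C4–C5–C8) is made last, by Baeyer–Villiger insertion of O2 into the C1–C3 bond of a 2-oxabicyclo[2.2.1]heptan-6-one.
2. The tetrahydrofuran ring (O7–C6–C5–C8–C1) is closed just before, by a methanolysis / acetyl-shift / 5-exo-tet cascade on a cyclopentanone cis-fused to an α-triflyloxy γ-lactone. Enabling feature: without O2, the atoms C1, C3, C4, C5, C8 form a cyclopentanone on which O7, the C4 oxygen and the C5–C6 bond are all cis, so the C4 oxygen can hold the C6 carboxyl as a γ-lactone and O7 reaches C6 once that lactone is opened.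
3. The C8–quaternary carbon bond comes from a hydrogen-atom-transfer radical conjugate addition of an exocyclic alkene (hydroazulene fragment A) to a cyclopentenone-fused lactone (fragment B); both new stereocenters arise in this one event by substrate control.
4. Fragment A: 4,4-dimethylcyclohex-2-enone, asymmetric conjugate addition (first stereocenter, by catalysis), Pd cycloalkenylation (five-membered ring), one-carbon ring expansion (seven-membered ring), Peterson-masked methylene. Fragment B: bought (1R,5S)-2-oxabicyclo[3.3.0]oct-6-en-3-one, hydroxylated, inverted and oxidised to the enone.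
5. Ring order: six-membered carbocycle (bought), cyclopentane, cycloheptane; then cyclopentene/γ-lactone (bought), tetrahydrofuran, δ-lactone.

Key step: step 14

Remark: core atoms carry the numbers of 2,7-dioxabicyclo[3.2.1]octan-3-one in all intermediates (C1 acetal carbon, O2, C3 lactone carbonyl, C4 acetoxy carbon, C5, C6 ester carbon, O7, C8 bearing the hydroazulene); Az is the 1,4,4-trimethyl-8-methylidenedecahydroazulen-1-yl group exactly as in the target; exo means the convex face (side of the ring-fusion hydrogens) and endo the concave face; it is assumed that the (S,R,R) phosphoramidite directs the zinc reagent to the same face of 1 as of cyclohex-2-enone.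

**Fragment A**

Step 1
Reactants: 1 4,4-dimethylcyclohex-2-en-1-one; 2 but-3-en-1-ylmagnesium bromide
Product: 5 [(3R)-3-(but-3-en-1-yl)-4,4-dimethylcyclohex-1-en-1-yl]oxy(trimethyl)silane, via di(but-3-en-1-yl)zinc 3 (not isolated), via zinc enolate 4 (not isolated)
Conditions: 2 (2 equiv), ZnCl2 (1 equiv), Et2O, 0 °C, then 1,4-dioxane, filtration; Cu(OTf)2 (2 mol%), (S,R,R)-O,O'-(1,1'-binaphthyl-2,2'-diyl) N,N-bis(1-phenylethyl)phosphoramidite (4 mol%), 1, toluene, −30 °C; then TMSOTf, −30 → 0 °C
Reagents that add atoms: trimethylsilyl trifluoromethanesulfonate, C[Si](C)(C)OS(=O)(=O)C(F)(F)F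
Why: Copper-catalysed asymmetric conjugate addition of a dialkylzinc to a cyclic enone, in which the chiral phosphoramidite selects the enone face and so sets C3 as R, followed by O-silylation of the zinc enolate, which fixes the enol ether regiochemistry needed for step 2.

Step 2
Reactants: 5 [(3R)-3-(but-3-en-1-yl)-4,4-dimethylcyclohex-1-en-1-yl]oxy(trimethyl)silane
Product: 6 (3aR,7aR)-7,7-dimethyl-3-methylideneoctahydro-4H-inden-4-one
Conditions: Pd(OAc)2 (10 mol%), O2 (1 atm), DMSO, 45 °C
Reagents that add atoms: none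
Why: Palladium diacetate-catalysed oxidative cycloalkenylation of a silyl enol ether with a pendant terminal alkene (5-exo attack on the internal alkene carbon, then β-hydride elimination to the exocyclic methylene), in which the three-atom tether forces the new C–C bond cis to the side chain and so gives the cis ring fusion.

Step 3
Reactants: 6 (3aR,7aR)-7,7-dimethyl-3-methylideneoctahydro-4H-inden-4-one
Product: 8 (3aR,8aR)-8,8-dimethyl-3-methylideneoctahydroazulen-4(1H)-one, via α-trimethylsilyl ketone 7 (not isolated)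
Conditions: TMSCHN2, Sc(OTf)3 (10 mol%), toluene, −20 °C; then 1 M HCl, THF, 0 °C
Reagents that add atoms: (trimethylsilyl)diazomethane, C[Si](C)(C)C=[N+]=[N-]
Why: Lewis acid-catalysed diazoalkane homologation of a cyclic ketone (Tiffeneau–Demjanov-type ring expansion), in which the less substituted α-methylene should migrate, so that the new carbon enters on the side away from the ring fusion and the two ring-fusion stereocenters stay untouched.

Step 4
Reactants: 8 (3aR,8aR)-8,8-dimethyl-3-methylideneoctahydroazulen-4(1H)-one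
Product: 9 (3aR,8aR)-8,8-dimethyl-3-methylidene-4-[(trimethylsilyl)methyl]decahydroazulen-4-ol
Conditions: Me3SiCH2Li, CeCl3, THF, −78 °C
Reagents that add atoms: (trimethylsilyl)methyllithium, [Li]C[Si](C)(C)C
Why: 1,2-Addition of the weakly basic organocerium reagent to the enolisable ketone gives the β-hydroxysilane of a Peterson olefination, which keeps the future exocyclic methylene masked during the radical coupling; the configuration of the new carbinol carbon is inconsequential because it is destroyed in step 10.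

**Fragment B**

Step 5
Reactants: 10 (1R,5S)-2-oxabicyclo[3.3.0]oct-6-en-3-one
Product: 11 4-exo-hydroxy derivative of lactone 10 (carbinol carbon R)
Conditions: KN(SiMe3)2, THF, −78 °C; then 3-phenyl-2-(phenylsulfonyl)oxaziridine, −78 °C
Reagents that add atoms: 3-phenyl-2-(phenylsulfonyl)oxaziridine, O=S(=O)(N1OC1c1ccccc1)c1ccccc1
Why: Electrophilic hydroxylation of the lactone enolate by an N-sulfonyloxaziridine, which should approach the convex face of the cis-fused bicycle and give the exo alcohol.

Step 6
Reactants: 11 4-exo-hydroxy derivative of lactone 10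
Product: 12 4-endo 4-nitrobenzoate of lactone 10 (carbinol carbon S)
Conditions: 4-nitrobenzoic acid, PPh3, DIAD, THF, 0 °C → rt
Reagents that add atoms: 4-nitrobenzoic acid, O=C(O)c1ccc(cc1)[N+](=O)[O-]
Why: Mitsunobu reaction, in which SN2 attack of the carboxylate on the oxyphosphonium ion inverts the carbinol carbon to the endo (S) configuration needed for the later backside displacement at C6.

Step 7
Reactants: 12 4-endo 4-nitrobenzoate of lactone 10
Product: 13 4-endo-hydroxy derivative of lactone 10 (carbinol carbon S)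
Conditions: K2CO3 (0.2 equiv), MeOH, 0 °C; then AcOH
Reagents that add atoms: none
Why: Base-catalysed transesterification of the activated aryl ester with methanol cleaves only the acyl C–O bond, so the inverted configuration is kept and any opened γ-lactone should reclose on acidification.

Step 8
Reactants: 13 4-endo-hydroxy derivative of lactone 10
Product: 14 4-endo tert-butyldimethylsilyl ether of lactone 10
Conditions: TBSCl, imidazole, DMF, rt
Reagents that add atoms: tert-butyldimethylsilyl chloride, CC(C)(C)[Si](C)(C)Cl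
Why: Standard silylation of a secondary alcohol, which protects the C6 oxygen through the oxidation, coupling and enolate steps without touching a stereocenter.

Step 9
Reactants: 14 4-endo tert-butyldimethylsilyl ether of lactone 10
Product: 16 4-endo-[(tert-butyldimethylsilyl)oxy]-cis-2-oxabicyclo[3.3.0]oct-6-ene-3,8-dione, via allylic alcohol 15 (not isolated)
Conditions: SeO2 (cat.), t-BuOOH, CH2Cl2, rt; then 1,1,1-triacetoxy-1,1-dihydro-1,2-benziodoxol-3(1H)-one, CH2Cl2, rt
Reagents that add atoms: tert-butyl hydroperoxide, CC(C)(C)OO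
Why: SeO2-catalysed allylic oxidation (ene reaction then [2,3]-sigmatropic shift, which should oxidise the ring methylene in preference to the ring-fusion methine and leave the alkene in place) followed by periodinane oxidation of the allylic alcohol gives the cyclopentenone without creating a stereocenter.

**Coupling and endgame**

Step 10
Reactants: 9 (3aR,8aR)-8,8-dimethyl-3-methylidene-4-[(trimethylsilyl)methyl]decahydroazulen-4-ol; 16 4-endo-[(tert-butyldimethylsilyl)oxy]-cis-2-oxabicyclo[3.3.0]oct-6-ene-3,8-dione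
Product: 18 6-exo-Az-4-endo-[(tert-butyldimethylsilyl)oxy]-cis-2-oxabicyclo[3.3.0]octane-3,8-dione, via β-hydroxysilane adduct 17 (not isolated)
Conditions: Fe(acac)3 (30 mol%), PhSiH3, EtOH/(CH2OH)2, 60 °C; then TsOH·H2O (cat.), CH2Cl2, 0 °C
Reagents that add atoms: none
Why: Iron hydride hydrogen atom transfer to the 1,1-disubstituted alkene gives the tertiary radical, whose Giese addition to the enone should form the C8–quaternary carbon bond on the convex face of the cis-hydroazulene (anti to the seven-membered ring) and anti to the C5 side chain of the enone, setting both new stereocenters by substrate control, and acid-catalysed Peterson elimination of the β-hydroxysilane then releases the exocyclic methylene.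

Step 11
Reactants: 18 6-exo-Az-4-endo-[(tert-butyldimethylsilyl)oxy]-cis-2-oxabicyclo[3.3.0]octane-3,8-dione
Product: 20 7-endo-acetoxy-6-exo-Az-4-endo-[(tert-butyldimethylsilyl)oxy]-cis-2-oxabicyclo[3.3.0]octane-3,8-dione, via α-hydroxy ketone 19 (not isolated)
Conditions: KN(SiMe3)2, THF, −78 °C; 3-phenyl-2-(phenylsulfonyl)oxaziridine; then Ac2O, −78 → 0 °C
Reagents that add atoms: 3-phenyl-2-(phenylsulfonyl)oxaziridine, O=S(=O)(N1OC1c1ccccc1)c1ccccc1; acetic anhydride, CC(=O)OC(C)=O
Why: Kinetic enolisation toward the C1 methylene (the C4 methine is shielded and carries the lactone oxygen), enolate hydroxylation by the N-sulfonyloxaziridine anti to the bulky C8 substituent, which should place the C1 oxygen cis to the C4 oxygen and to the C5–C6 bond, and O-acetylation of the alkoxide in the same flask.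

Step 12
Reactants: 20 7-endo-acetoxy-6-exo-Az-4-endo-[(tert-butyldimethylsilyl)oxy]-cis-2-oxabicyclo[3.3.0]octane-3,8-dione
Product: 21 7-endo-acetoxy-6-exo-Az-4-endo-hydroxy-cis-2-oxabicyclo[3.3.0]octane-3,8-dione
Conditions: HF·pyridine, pyridine, THF, 0 °C → rt
Reagents that add atoms: none
Why: Fluoride cleavage of the silyl ether under buffered conditions that should leave the acetate, the lactone and the exocyclic alkene untouched.

Step 13
Reactants: 21 7-endo-acetoxy-6-exo-Az-4-endo-hydroxy-cis-2-oxabicyclo[3.3.0]octane-3,8-dione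
Product: 22 7-endo-acetoxy-6-exo-Az-4-endo-[(trifluoromethylsulfonyl)oxy]-cis-2-oxabicyclo[3.3.0]octane-3,8-dione
Conditions: Tf2O, pyridine, CH2Cl2, −30 °C
Reagents that add atoms: trifluoromethanesulfonic anhydride, O=S(=O)(OS(=O)(=O)C(F)(F)F)C(F)(F)F
Why: O-Sulfonylation of the α-hydroxy lactone, which activates C6 with retention of its S configuration and at the same time makes the lactone carbonyl the most electrophilic site of the molecule.

Step 14
Reactants: 22 7-endo-acetoxy-6-exo-Az-4-endo-[(trifluoromethylsulfonyl)oxy]-cis-2-oxabicyclo[3.3.0]octane-3,8-dione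
Product: 25 methyl 5-endo-acetoxy-7-anti-Az-6-oxo-2-oxabicyclo[2.2.1]heptane-3-exo-carboxylate, via ring-opened methyl ester 23 (not isolated), via acetyl-shifted alcohol 24 (not isolated)
Conditions: NaOMe (1.05 equiv), MeOH/THF, −40 → 0 °C
Reagents that add atoms: sodium methoxide, [Na+].[O-]C
Why: Proposed new method: methoxide should add to the γ-lactone carbonyl, which the α-triflate and ring strain make far more electrophilic than the acetate, and unzip it to the C6 methyl ester and the C4 alkoxide (23); a 1,3 O-to-O acetyl shift through a six-membered cyclic orthoester anion, possible because the C1 and C4 oxygens are cis on the cyclopentanone, then parks the acetate on C4 and frees the C1 alkoxide (24), which displaces the triflate at C6. The closest known reaction type is the base-mediated methanolytic ring contraction of α-triflyloxy lactones, in which the oxygen set free by methanolysis displaces the α-triflate to give a cyclic ether carboxylate; here that displacement is handed on to a second oxygen by acyl transfer. The tetrahydrofuran ring O7–C6–C5–C8–C1 closes in the 5-exo-tet mode and thereby creates the 2-oxabicyclo[2.2.1]heptane, while the γ-lactone ring is given up. C6 is set by SN2 inversion of the S-configured triflate (itself fixed in steps 5 and 6), which places the ester exo and out of reach of the C4 oxygen; C1, C4, C5 and C8 are carried through unchanged. The step needs ring closure by O7 instead of oxetane formation by the C4 alkoxide (4-exo-tet) and attack of methoxide on the lactone instead of the acetate; the kinetic preference for five- over four-membered closure, the fast intramolecular acyl shift, one equivalent of base and low temperature should secure both.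

Step 15
Reactants: 25 methyl 5-endo-acetoxy-7-anti-Az-6-oxo-2-oxabicyclo[2.2.1]heptane-3-exo-carboxylate
Product: 26 methyl (1S,4S,5R,6R,8R)-4-acetoxy-3-oxo-8-Az-2,7-dioxabicyclo[3.2.1]octane-6-carboxylate (CNP0215240.1)
Conditions: Me3SiOOSiMe3, TMSOTf (10 mol%), CH2Cl2, −78 → −40 °C
Reagents that add atoms: bis(trimethylsilyl) peroxide, C[Si](C)(C)OO[Si](C)(C)C
Why: Baeyer–Villiger oxidation with a silyl peroxide that should not epoxidise the exocyclic alkene, in which the alkoxy-substituted bridgehead carbon C1 migrates with retention in preference to the acetoxy-bearing C4 (as known for oxanorbornanones), inserting O2 between C1 and C3 and completing the 2,7-dioxabicyclo[3.2.1]octan-3-one.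

**Compound list**

1 | 4,4-dimethylcyclohex-2-en-1-one | CC1(C)CCC(=O)C=C1 | starting material
2 | but-3-en-1-ylmagnesium bromide | C=CCC[Mg]Br | starting material
3 | di(but-3-en-1-yl)zinc | C=CCC[Zn]CCC=C | intermediate
4 | zinc enolate: but-3-en-1-ylzinc (3R)-3-(but-3-en-1-yl)-4,4-dimethylcyclohex-1-en-1-olate | C=CCC[Zn]OC1=C[C@@H](CCC=C)C(C)(C)CC1 | intermediate
5 | [(3R)-3-(but-3-en-1-yl)-4,4-dimethylcyclohex-1-en-1-yl]oxy(trimethyl)silane | CC1(C)CCC(O[Si](C)(C)C)=C[C@H]1CCC=C | intermediate
6 | (3aR,7aR)-7,7-dimethyl-3-methylideneoctahydro-4H-inden-4-one (cis-fused) | O=C1CCC(C)(C)[C@@H]2CCC(=C)[C@H]12 | intermediate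
7 | α-trimethylsilyl ketone: (3aR,8aR)-8,8-dimethyl-3-methylidene-5-(trimethylsilyl)octahydroazulen-4(1H)-one, either C5 epimer | O=C1C([Si](C)(C)C)CCC(C)(C)[C@@H]2CCC(=C)[C@H]12 | intermediate
8 | (3aR,8aR)-8,8-dimethyl-3-methylideneoctahydroazulen-4(1H)-one (cis-fused) | O=C1CCCC(C)(C)[C@@H]2CCC(=C)[C@H]12 | intermediate
9 | (3aR,8aR)-8,8-dimethyl-3-methylidene-4-[(trimethylsilyl)methyl]decahydroazulen-4-ol, either C4 epimer | C[Si](C)(C)CC1(O)CCCC(C)(C)[C@@H]2CCC(=C)[C@H]12 | intermediate
10 | (1R,5S)-2-oxabicyclo[3.3.0]oct-6-en-3-one | O=C1O[C@@H]2CC=C[C@@H]2C1 | starting material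
11 | 4-exo-hydroxy derivative of lactone 10 (carbinol carbon R; OH cis to the ring-fusion hydrogens) | O=C1O[C@@H]2CC=C[C@@H]2[C@H]1O | intermediate
12 | 4-endo 4-nitrobenzoate of lactone 10 (carbinol carbon S; acyloxy group on the concave face) | O=C1O[C@@H]2CC=C[C@@H]2[C@@H]1OC(=O)c1ccc(cc1)[N+](=O)[O-] | intermediate
13 | 4-endo-hydroxy derivative of lactone 10 (carbinol carbon S) | O=C1O[C@@H]2CC=C[C@@H]2[C@@H]1O | intermediate
14 | 4-endo tert-butyldimethylsilyl ether of lactone 10 | O=C1O[C@@H]2CC=C[C@@H]2[C@@H]1O[Si](C)(C)C(C)(C)C | intermediate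
15 | allylic alcohol: 8-hydroxy derivative of 14, either C8 epimer | O=C1O[C@@H]2C(O)C=C[C@@H]2[C@@H]1O[Si](C)(C)C(C)(C)C | intermediate
16 | 4-endo-[(tert-butyldimethylsilyl)oxy]-cis-2-oxabicyclo[3.3.0]oct-6-ene-3,8-dione (bicycle C1, C4, C5, C6, C7, C8 = core C4, C6, C5, C8, C1, C3) | O=C1O[C@@H]2C(=O)C=C[C@@H]2[C@@H]1O[Si](C)(C)C(C)(C)C | intermediate
17 | β-hydroxysilane adduct: compound 18 with C(OH)CH2SiMe3 in place of the exocyclic C=CH2 of Az | C[Si](C)(C)CC1(O)CCCC(C)(C)[C@@H]2CC[C@@](C)([C@@H]3CC(=O)[C@H]4OC(=O)[C@@H](O[Si](C)(C)C(C)(C)C)[C@@H]34)[C@H]12 | intermediate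
18 | 6-exo-Az-4-endo-[(tert-butyldimethylsilyl)oxy]-cis-2-oxabicyclo[3.3.0]octane-3,8-dione (Az trans to the C5 side chain) | C=C1CCCC(C)(C)[C@@H]2CC[C@@](C)([C@@H]3CC(=O)[C@H]4OC(=O)[C@@H](O[Si](C)(C)C(C)(C)C)[C@@H]34)[C@H]12 | intermediate
19 | α-hydroxy ketone: 7-endo-hydroxy derivative of 18 (core C1 hydroxyl cis to the ring-fusion oxygen) | C=C1CCCC(C)(C)[C@@H]2CC[C@@](C)([C@@H]3[C@@H](O)C(=O)[C@H]4OC(=O)[C@@H](O[Si](C)(C)C(C)(C)C)[C@@H]34)[C@H]12 | intermediate
20 | 7-endo-acetoxy-6-exo-Az-4-endo-[(tert-butyldimethylsilyl)oxy]-cis-2-oxabicyclo[3.3.0]octane-3,8-dione | C=C1CCCC(C)(C)[C@@H]2CC[C@@](C)([C@@H]3[C@@H](OC(C)=O)C(=O)[C@H]4OC(=O)[C@@H](O[Si](C)(C)C(C)(C)C)[C@@H]34)[C@H]12 | intermediate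
21 | 7-endo-acetoxy-6-exo-Az-4-endo-hydroxy-cis-2-oxabicyclo[3.3.0]octane-3,8-dione | C=C1CCCC(C)(C)[C@@H]2CC[C@@](C)([C@@H]3[C@@H](OC(C)=O)C(=O)[C@H]4OC(=O)[C@@H](O)[C@@H]34)[C@H]12 | intermediate
22 | 7-endo-acetoxy-6-exo-Az-4-endo-[(trifluoromethylsulfonyl)oxy]-cis-2-oxabicyclo[3.3.0]octane-3,8-dione (core C6 S) | C=C1CCCC(C)(C)[C@@H]2CC[C@@](C)([C@@H]3[C@@H](OC(C)=O)C(=O)[C@H]4OC(=O)[C@@H](OS(=O)(=O)C(F)(F)F)[C@@H]34)[C@H]12 | intermediate
23 | ring-opened methyl ester: cyclopentanone with C1 acetoxy, C4 hydroxyl (as its sodium alkoxide), C5 side chain CH(OTf)CO2Me and C8 Az, the three oxygenated substituents cis and Az trans | C=C1CCCC(C)(C)[C@@H]2CC[C@@](C)([C@@H]3[C@@H](OC(C)=O)C(=O)[C@@H](O)[C@H]3[C@H](OS(=O)(=O)C(F)(F)F)C(=O)OC)[C@H]12 | intermediate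
24 | acetyl-shifted alcohol: as 23 but with C4 acetoxy and C1 hydroxyl (as its sodium alkoxide) | C=C1CCCC(C)(C)[C@@H]2CC[C@@](C)([C@@H]3[C@@H](O)C(=O)[C@@H](OC(C)=O)[C@H]3[C@H](OS(=O)(=O)C(F)(F)F)C(=O)OC)[C@H]12 | intermediate
25 | methyl 5-endo-acetoxy-7-anti-Az-6-oxo-2-oxabicyclo[2.2.1]heptane-3-exo-carboxylate (Az anti to the O2–C3 bridge of this bicycle) | C=C1CCCC(C)(C)[C@@H]2CC[C@@](C)([C@@H]3[C@@H]4C(=O)[C@@H](OC(C)=O)[C@H]3[C@H](C(=O)OC)O4)[C@H]12 | intermediate
26 | methyl (1S,4S,5R,6R,8R)-4-acetoxy-3-oxo-8-[(1R,3aR,8aS)-1,4,4-trimethyl-8-methylidenedecahydroazulen-1-yl]-2,7-dioxabicyclo[3.2.1]octane-6-carboxylate (CNP0215240.1) | C=C1CCCC(C)(C)[C@@H]2CC[C@@](C)([C@@H]3[C@@H]4OC(=O)[C@@H](OC(C)=O)[C@H]3[C@H](C(=O)OC)O4)[C@H]12 | target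

**Totals**

Total step count: 15. Longest linear sequence: 11 steps (steps 5 to 9, then 10 to 15); fragment A takes 4 steps (1 to 4).

**Steps most likely to fail**

Step 14 (proposed new method). The C4 alkoxide set free by methanolysis may close the four-membered ring before the acetyl group has shifted, or methoxide may cleave the acetate so that the cascade stalls and the α-ketol epimerises. The fallback uses known chemistry and sets out from alcohol 21. Mesylation (MsCl, Et3N, CH2Cl2, 0 °C) should give 7-endo-acetoxy-6-exo-Az-4-endo-(methylsulfonyloxy)-cis-2-oxabicyclo[3.3.0]octane-3,8-dione F1. Because a mesylate is displaced far more slowly than a triflate, K2CO3 in MeOH (0 °C → rt) should first remove the C1 acetate and open the lactone by plain transesterification. Ordinary 5-exo-tet Williamson etherification by the C1 alkoxide should then give methyl 7-anti-Az-5-endo-hydroxy-6-oxo-2-oxabicyclo[2.2.1]heptane-3-exo-carboxylate F2. Acetylation (Ac2O, pyridine, DMAP) returns to the route at 25.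

Step 10. The iron hydride may reduce the hindered tertiary radical (net hydrogenation of the alkene) or transfer hydrogen to the enone before the C–C bond forms. The fallback generates the same radical without a metal hydride and sets out from 9. Mukaiyama hydration (Co(acac)2, PhSiH3, O2, i-PrOH) should give cis-fused 3,8,8-trimethyl-4-[(trimethylsilyl)methyl]decahydroazulene-3,4-diol F3. KH (THF, 0 °C) should trigger the Peterson elimination to cis-fused 1,4,4-trimethyl-8-methylidenedecahydroazulen-1-ol F4. Methyl chlorooxoacetate (Et3N, DMAP, CH2Cl2) should give methyl 1,4,4-trimethyl-8-methylidenedecahydroazulen-1-yl oxalate F5, and CsOH (THF/H2O) the cesium 1,4,4-trimethyl-8-methylidenedecahydroazulen-1-yl oxalate F6. Blue-light irradiation of F6 with Ir[dF(CF3)ppy]2(dtbbpy)PF6 (1 mol%), water and enone 16 in DME/DMF should give the decarboxylative Giese adduct directly, which is 18, where the route is rejoined.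

Step 15. The exocyclic double bond may be oxidised or shifted into the ring by the Lewis acid, and the acylal product may be cleaved by acid. The fallback masks the alkene and sets out from 25. Pyridinium tribromide (CH2Cl2, −78 °C) should give methyl 5-endo-acetoxy-7-anti-[8-bromo-8-(bromomethyl)-1,4,4-trimethyldecahydroazulen-1-yl]-6-oxo-2-oxabicyclo[2.2.1]heptane-3-exo-carboxylate F7. A conventional buffered Baeyer–Villiger oxidation (mCPBA, NaHCO3, CH2Cl2, 0 °C) should give methyl 4-acetoxy-8-[8-bromo-8-(bromomethyl)-1,4,4-trimethyldecahydroazulen-1-yl]-3-oxo-2,7-dioxabicyclo[3.2.1]octane-6-carboxylate F8. Zn dust (NH4Cl, THF/EtOH, 0 °C) should regenerate the methylene by reductive debromination and arrive at 26.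

Further compounds
F1 | step 14 | 7-endo-acetoxy-6-exo-Az-4-endo-(methylsulfonyloxy)-cis-2-oxabicyclo[3.3.0]octane-3,8-dione | C=C1CCCC(C)(C)[C@@H]2CC[C@@](C)([C@@H]3[C@@H](OC(C)=O)C(=O)[C@H]4OC(=O)[C@@H](OS(C)(=O)=O)[C@@H]34)[C@H]12
F2 | step 14 | methyl 7-anti-Az-5-endo-hydroxy-6-oxo-2-oxabicyclo[2.2.1]heptane-3-exo-carboxylate | C=C1CCCC(C)(C)[C@@H]2CC[C@@](C)([C@@H]3[C@@H]4C(=O)[C@@H](O)[C@H]3[C@H](C(=O)OC)O4)[C@H]12
F3 | step 10 | cis-fused 3,8,8-trimethyl-4-[(trimethylsilyl)methyl]decahydroazulene-3,4-diol (ring-fusion centres as in 9, either epimer at C3 and C4) | C[Si](C)(C)CC1(O)CCCC(C)(C)[C@@H]2CCC(C)(O)[C@H]12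
F4 | step 10 | cis-fused 1,4,4-trimethyl-8-methylidenedecahydroazulen-1-ol (ring-fusion centres as in the target, either C1 epimer) | C=C1CCCC(C)(C)[C@@H]2CCC(C)(O)[C@H]12
F5 | step 10 | methyl 1,4,4-trimethyl-8-methylidenedecahydroazulen-1-yl oxalate | C=C1CCCC(C)(C)[C@@H]2CCC(C)(OC(=O)C(=O)OC)[C@H]12
F6 | step 10 | cesium 1,4,4-trimethyl-8-methylidenedecahydroazulen-1-yl oxalate | C=C1CCCC(C)(C)[C@@H]2CCC(C)(OC(=O)C(=O)[O-])[C@H]12.[Cs+]
F7 | step 15 | methyl 5-endo-acetoxy-7-anti-[8-bromo-8-(bromomethyl)-1,4,4-trimethyldecahydroazulen-1-yl]-6-oxo-2-oxabicyclo[2.2.1]heptane-3-exo-carboxylate | BrCC1(Br)CCCC(C)(C)[C@@H]2CC[C@@](C)([C@@H]3[C@@H]4C(=O)[C@@H](OC(C)=O)[C@H]3[C@H](C(=O)OC)O4)[C@H]12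
F8 | step 15 | methyl 4-acetoxy-8-[8-bromo-8-(bromomethyl)-1,4,4-trimethyldecahydroazulen-1-yl]-3-oxo-2,7-dioxabicyclo[3.2.1]octane-6-carboxylate | BrCC1(Br)CCCC(C)(C)[C@@H]2CC[C@@](C)([C@@H]3[C@@H]4OC(=O)[C@@H](OC(C)=O)[C@H]3[C@H](C(=O)OC)O4)[C@H]12
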